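## Structural features

The target is a flavanone: a chroman-4-one (rings A and C) whose C2 carries ring B. Ring B is fused in linear fashion, through C4' and C5', to a 2,2-dimethyl-2H-pyran (ring D) and has a free hydroxyl at C2', ortho to the bond to C2. Ring A is a fully differentiated phloroglucinol: its three oxygens are O1 of ring C, the chelated 5-OH and the 7-OH. C6 is unsubstituted, and C8, between C8a and C7, carries a 3-hydroxy-3-methylbutyl chain ending in a tertiary carbinol. C2 (S) is the only stereocentre and has no stereogenic neighbour. It is benzylic, bonded to O1 and beta to the C4 carbonyl, so it can be lost by retro-oxa-Michael opening of ring C in base or by ionisation of O1–C2 in acid, which the ortho and para oxygens of ring B assist. The other fragile groups are the styrene-type double bond of ring D, the free phenols, and the tertiary alcohol, which in acid can cyclise onto the 7-OH to a dimethylchroman. The real difficulty is threefold: telling three equivalent phloroglucinol oxygens apart so that the chain ends at C8 and not C6, setting and keeping C2, and making ring D linear and not angular. The key step uses the fact that the fragment O1–C8a–C8–CH2–CH2–C(OH)Me2 is a ring-opened 3,4-dihydrocoumarin, with O1 as the lactone oxygen and the carbinol carbon as the lactone carbonyl carbon.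

## Logic of the disconnections

**22 to 21.** The three aryl O–CH2 acetal bonds on O5, O7 and O2' are cut last. Free phenols would stop the base-mediated condensation and would compete for the catalyst of the ring closure. One kind of acetal on all three oxygens means a single final operation. The forward step must hydrolyse three acetals without ionising the tertiary carbinol, adding to the ring D alkene or opening ring C.

**21 to 20.** The O1–C2 bond is cut. C2 is the only stereocentre and sits on this bond, so opening ring C leaves an achiral enone and reduces the stereochemical problem to one catalyst-controlled conjugate addition. The forward step demands that the oxygen destined to be O1 is the only free phenol in 20, and that closure is enantioselective under conditions that do not reopen the ring.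

**20 to 11 and 18.** The C2–C3 bond, which is the Cα=Cβ double bond of 20, is cut. This divides the molecule into a ring A methyl ketone and a ring B/ring D aldehyde of similar size, so the route becomes convergent. The forward condensation needs base-stable protecting groups and a non-enolisable aldehyde, both of which hold.

**11 to 7 through 10 and 9.** The CH3–C(O) bond of the acetyl group is cut first and then the aryl–carbonyl bond C4a–C4. Lewis-acid acylation would not tolerate the acetals. A phenol-directed ortho-formylation followed by methyl addition and oxidation puts the carbonyl carbon only next to the free oxygen. The demand is that the free phenol has one open ortho position, which is true in 7 because the other ortho carbon carries the chain.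

**7 to 5 (key).** Both C–CH3 bonds of the carbinol are cut and the carbinol carbon is reconnected to the free phenol oxygen as a lactone carbonyl. One ring then accounts for the chain, its carbinol terminus and the differentiation of O1 from O5 and O7. The forward step needs protecting groups inert to a Grignard reagent and a non-acidic work-up. Acetals on 5 meet this, and the tertiary alcohol can be left unprotected for the rest of the route.

**5 to 4, and 4 to 1 and 2.** The acetal O–C bonds are cut, then the aryl C4a–C4 bond and the lactone acyl–O bond. Because the three ring positions of 1 are equivalent, the annulation has no regiochemical issue and the symmetry is broken only by the act of lactonisation. The forward step must stop after one annulation.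

**18 to 15, 14, 12 and 13.** In ring D the O–CMe2 bond and the aryl–CH= bond are cut, which leads back through an aryl propargyl ether to 12 and 13. The forward rearrangement must go to C5 of the benzaldehyde and not to C3. This is the reason for capping O2 in 15 before heating.

## Other disconnections considered

**Alternative 1:** The cut is C3–C4 of ring C, with O1–C2 already in place as an enol ether. In the forward step A2, a ring A benzaldehyde whose ortho oxygen carries the 1-arylvinyl group of ring B, would meet a cationic monovalent rhodium catalyst made from [Rh(cod)Cl]2, a chiral bisphosphine and AgBF4. Oxidative addition of the formyl C–H bond, hydride transfer to the oxygen-bearing alkene carbon (the future C2) and reductive elimination of C3–C4 would give A1.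
- In its favour: C2 would be created in an irreversible, catalyst-controlled hydrometalation and not by a conjugate addition that can run backwards. Erosion of enantiomeric purity during ring closure is therefore less of a concern than in step 11, and on this point alternative 1 is the better plan. The step is also redox-neutral and adds no atoms.
- Against it here:
  - A2 is hard to make and to keep. The α-aryl enol ether of a doubly ortho-substituted phenol would most likely come from methylenation of the aryl ester with the aldehyde masked, and ring B makes it very prone to hydrolysis.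
  - Closure of a six-membered ketone by hydroacylation competes with decarbonylation, and the aldehyde is flanked by two ortho oxygens.
  - Hydride must go to the more substituted carbon of a 1,1-disubstituted alkene.
  - The ring D alkene and the acetal oxygens are extra ligands for the cationic metal.
  - The tertiary alcohol needs its own silyl group.
- Comparison: structurally a ring A with O1 as the only free oxygen beside the chain is still needed, so the route would start from 9 and would not replace the lactone opening. Mechanistically it trades a reversible polar closure for an organometallic closure on a less precedented ring size and alkene type. In step count, the stretch from 9 to A1 (silylation, esterification, methylenation, hydroacylation) is at least as long as steps 5, 6, 10 and 11. The final deprotection problem is the same in both plans.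

**Alternative 2:** The cut takes both bonds that ring A makes to ring C, C8a–O1 and C4a–C4, in one operation. In the forward step CsF would release the aryne A6 from the ortho-silylaryl triflate A4 in the presence of the ring B acrylic acid A5. The carboxylate oxygen would add to C8a, the aryl anion at C4a would attack the acyl carbon, and collapse of the four-membered intermediate would give the 2'-hydroxychalcone A3.
- In its favour: it is fully convergent and removes the formylation, methyl addition, oxidation and aldol steps. The acetal oxygen at C5 places the developing carbanion on the adjacent C4a and so sends the oxygen nucleophile to C8a. As a regiochemical device this is the equal of the lone-phenol control of the chosen plan.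
- Against it here:
  - A4 is a pentasubstituted arene. Its preparation still needs a phenol in which one oxygen is marked out beside the chain, most simply 7, followed by acetal protection of the tertiary alcohol, ortho-bromination, silylation, silyl migration and triflation.
  - The required attack is at the aryne carbon next to the chain, so sterics oppose electronics.
  - Protonation of the aryl anion by the acid would give a simple aryl ester instead of the ketone.
  - The enone of A3 can close ring C without control under fluoride and carboxylate.
  - The tertiary acetal must later come off in acid, which the target tolerates least.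
- Comparison: structurally the differentiation problem is moved into A4, not solved. Mechanistically two bonds form in one less predictable step, against two sequential polar steps. A3 is a chalcone, so C2 still depends on the same enantioselective oxa-Michael closure and the plans are equal there. In step economy, what is saved after the coupling is spent on A4 and A5.

**Alternative 3:** The cut takes O1–C2 and C3–C4 together, with C4 at the ether oxidation level. In the forward step 9, trimethyl orthoformate A10 and a chiral phosphoric acid would give the 4-methoxy ortho-quinone methide A9. This would add the vinyl group of the ring B hydroxystyrene A8 to give the (2S,4S)-4-methoxyflavan A7.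
- In its favour: it starts from 9, closes ring C and sets C2 in one catalytic step, and the free phenol of A8 is both a handle for the catalyst and the free 2'-OH of the target. The regiochemistry of ring C comes again from the lone phenol, so it is equal there. Up to ring closure it is shorter than the chosen plan, and on that count it is the better one.
- Against it here:
  - C4 arrives as a methyl ether and must be oxidised to the ketone in the presence of ring D, a free phenol and two very electron-rich rings. That is at least two further steps of uncertain chemoselectivity, which cancels the saving.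
  - A9 is strongly stabilised by three ring oxygens and the methoxy group, so the addition is likely stepwise through a benzylic cation at C2. Catalyst control then rests on ion pairing, and the acid can re-ionise O1–C2.
  - A8 is an acid-sensitive, polymerisable styrene.
  - The acetals and the tertiary alcohol must survive acid plus orthoformate.
- Comparison: structurally it is equal on ring A. Mechanistically it is a cationic cycloaddition against a hydrogen-bond-directed conjugate addition. In step economy it is better before ring closure and worse after it.

Key step: step 3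

Remark on the structures: 5 and 7 map onto the target without change (lactone oxygen = O1, lactone C4a = C8). One point in ring B needed correcting. With the 2-OH of the propargyl ether left free, the rearrangement is expected to go to C3 and give the angular 5-hydroxychromene, so O2 is capped (15) before heating.

Assumption: which pseudoenantiomer of the cinchona thiourea delivers (2S) is not predicted with certainty. The quinidine-derived catalyst is written in step 11, and the quinine-derived one takes its place if the sense is opposite.

## Route

Step 1
Reactants: 1 phloroglucinol; 2 acrylic acid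
Product: 4 5,7-dihydroxychroman-2-one, via hydroarylation acid 3 (not isolated)
Conditions: Amberlyst-15, toluene, 110 °C, Dean–Stark; 1 in slight excess
Reagents that add atoms: none
Why: Acid-catalysed conjugate hydroarylation (Friedel–Crafts-type Michael addition) of the arene to acrylic acid, then lactonisation with removal of water; all three ring positions of 1 are equivalent, and the excess of 1 limits a second annulation.

Step 2
Reactants: 4 5,7-dihydroxychroman-2-one
Product: 5 5,7-bis(methoxymethoxy)chroman-2-one
Conditions: MOMCl, iPr2NEt, CH2Cl2, 0 °C → rt
Reagents that add atoms: chloromethyl methyl ether, COCCl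
Why: Williamson-type O-alkylation of both phenols under amine base; no alkoxide or hydroxide is present, so the aryl lactone stays closed and its oxygen stays distinct from the other two.

Step 3
Reactants: 5 5,7-bis(methoxymethoxy)chroman-2-one
Product: 7 2-(3-hydroxy-3-methylbutyl)-3,5-bis(methoxymethoxy)phenol, via ring-opened methyl ketone 6 (not isolated)
Conditions: MeMgBr (4 equiv), THF, 0 °C → rt; sat. aq. NH4Cl
Reagents that add atoms: methylmagnesium bromide, C[Mg]Br
Why: MeMgBr adds to the lactone carbonyl and the tetrahedral magnesium hemiketalate collapses by expelling the aryloxide, the future O1, to give methyl ketone 6 as its magnesium phenoxide. The ketone is more electrophilic than the starting aryl ester and takes a second equivalent to give the tertiary alkoxide, which NH4Cl protonates to 7. The closest known reaction type is the double Grignard addition to 3,4-dihydrocoumarins that gives 2-(3-hydroxy-3-methylbutyl)phenols, the classical entry to 2,2-dimethylchromans. No ring is closed (the lactone ring is opened) and no stereocentre is formed. The selectivity needed is chemoselectivity and completeness: the acetals offer no electrophilic site, so the lactone is the only acceptor, and excess reagent at 0 °C to room temperature drives both additions. The later regiochemistry is built in, because the oxygen released is the lactone oxygen; it is therefore the only unprotected phenol and sits ortho to the chain, which fixes the chain at C8 beside O1. The work-up stays non-acidic because acid would cyclise 7 to a 2,2-dimethylchroman.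

Step 4
Reactants: 7 2-(3-hydroxy-3-methylbutyl)-3,5-bis(methoxymethoxy)phenol
Product: 9 2-hydroxy-3-(3-hydroxy-3-methylbutyl)-4,6-bis(methoxymethoxy)benzaldehyde, via ortho-hydroxymethyl phenol 8 (not isolated)
Conditions: MgCl2, Et3N, (CH2O)n, MeCN, 80 °C; aq. citric acid work-up
Reagents that add atoms: paraformaldehyde (formaldehyde), C=O
Why: Magnesium-mediated ortho-specific formylation of a phenol (Casnati–Skattebøl reaction): the magnesium phenoxide delivers formaldehyde to its ortho carbon and a second formaldehyde oxidises the benzylic alkoxide by hydride transfer. The other ortho position carries the chain and the acetal oxygens cannot direct, so only the future C4a reacts.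

Step 5
Reactants: 9 2-hydroxy-3-(3-hydroxy-3-methylbutyl)-4,6-bis(methoxymethoxy)benzaldehyde
Product: 10 2-(1-hydroxyethyl)-6-(3-hydroxy-3-methylbutyl)-3,5-bis(methoxymethoxy)phenol
Conditions: MeMgBr (4 equiv), THF, −20 → 0 °C; sat. aq. NH4Cl; used crude
Reagents that add atoms: methylmagnesium bromide, C[Mg]Br
Why: Grignard 1,2-addition to the aldehyde after deprotonation of the two hydroxyl groups; the new carbinol centre forms as a racemate and is removed in step 6.

Step 6
Reactants: 10 2-(1-hydroxyethyl)-6-(3-hydroxy-3-methylbutyl)-3,5-bis(methoxymethoxy)phenol
Product: 11 1-[2-hydroxy-3-(3-hydroxy-3-methylbutyl)-4,6-bis(methoxymethoxy)phenyl]ethan-1-one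
Conditions: activated MnO2 (excess), CH2Cl2, rt
Reagents that add atoms: none
Why: Heterogeneous MnO2 oxidation of a benzylic secondary alcohol, which leaves the tertiary alcohol and the acetals untouched; the neutral medium limits loss of water from the ortho-hydroxybenzylic alcohol.

Step 7
Reactants: 12 2,4-dihydroxybenzaldehyde; 13 3-chloro-3-methylbut-1-yne
Product: 14 2-hydroxy-4-[(2-methylbut-3-yn-2-yl)oxy]benzaldehyde
Conditions: K2CO3, KI, CuI (copper monoiodide, cat.), acetone, 55 °C
Reagents that add atoms: none
Why: Copper-assisted Williamson-type O-alkylation of a phenol by a tertiary propargylic chloride; the 4-OH is the more acidic and is not tied up in the hydrogen bond to the aldehyde, so it is alkylated selectively.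

Step 8
Reactants: 14 2-hydroxy-4-[(2-methylbut-3-yn-2-yl)oxy]benzaldehyde
Product: 15 2-(methoxymethoxy)-4-[(2-methylbut-3-yn-2-yl)oxy]benzaldehyde
Conditions: MOMCl, iPr2NEt, DMAP (cat.), CH2Cl2, 0 → 40 °C
Reagents that add atoms: chloromethyl methyl ether, COCCl
Why: Acetal protection of the chelated 2-OH; it removes the hydrogen-bonded chelate that would steer the next step to C3, and it supplies the ring B protecting group.

Step 9
Reactants: 15 2-(methoxymethoxy)-4-[(2-methylbut-3-yn-2-yl)oxy]benzaldehyde
Product: 18 7-(methoxymethoxy)-2,2-dimethyl-2H-chromene-6-carbaldehyde, via ortho-allenyl phenol 16 (not isolated), via ortho-quinone methide 17 (not isolated)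
Conditions: PhNEt2, 180 °C
Reagents that add atoms: none
Why: Aryl propargyl ether Claisen rearrangement: a [3,3] shift to C5, enolisation to the allenyl phenol, a 1,5-hydrogen shift and an oxa-6π electrocyclisation give the 2,2-dimethylchromene. With O2 capped there is no chelate-induced bond fixation towards C3, and C3 is the more crowded site between two alkoxy groups, so the shift should go to C5 and give the linear fusion.

Step 10
Reactants: 11 1-[2-hydroxy-3-(3-hydroxy-3-methylbutyl)-4,6-bis(methoxymethoxy)phenyl]ethan-1-one; 18 7-(methoxymethoxy)-2,2-dimethyl-2H-chromene-6-carbaldehyde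
Product: 20 (E)-1-[2-hydroxy-3-(3-hydroxy-3-methylbutyl)-4,6-bis(methoxymethoxy)phenyl]-3-[7-(methoxymethoxy)-2,2-dimethyl-2H-chromen-6-yl]prop-2-en-1-one, via aldol adduct 19 (not isolated)
Conditions: KOH (50% aq.), EtOH, rt; brought to pH 6 at 0 °C
Reagents that add atoms: none
Why: Claisen–Schmidt condensation: the enolate of the methyl ketone adds to the non-enolisable aldehyde and E1cB loss of water gives the E-enone. The acetals and both alkenes are base-stable, and the phenoxide form keeps ring C open until work-up.

Step 11
Reactants: 20 (E)-1-[2-hydroxy-3-(3-hydroxy-3-methylbutyl)-4,6-bis(methoxymethoxy)phenyl]-3-[7-(methoxymethoxy)-2,2-dimethyl-2H-chromen-6-yl]prop-2-en-1-one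
Product: 21 (2S)-8-(3-hydroxy-3-methylbutyl)-5,7-bis(methoxymethoxy)-2-[7-(methoxymethoxy)-2,2-dimethyl-2H-chromen-6-yl]chroman-4-one
Conditions: 9-amino-9-deoxy-epi-quinidine 3,5-bis(trifluoromethyl)phenylthiourea (10 mol%), toluene, −15 → 0 °C; stopped at full conversion
Reagents that add atoms: none
Why: Catalytic enantioselective intramolecular oxa-Michael addition of a 2'-hydroxychalcone (6-endo-trig): the quinuclidine nitrogen activates the only free phenol while the thiourea binds the enone carbonyl, so the oxygen is delivered to one face of Cβ and sets C2 as S. Every other phenol is an acetal, so ring C can close only through the oxygen released in step 3.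

Step 12
Reactants: 21 (2S)-8-(3-hydroxy-3-methylbutyl)-5,7-bis(methoxymethoxy)-2-[7-(methoxymethoxy)-2,2-dimethyl-2H-chromen-6-yl]chroman-4-one
Product: 22 (2S)-5,7-dihydroxy-2-(7-hydroxy-2,2-dimethyl-2H-chromen-6-yl)-8-(3-hydroxy-3-methylbutyl)chroman-4-one
Conditions: 2 M aq. HCl, MeOH/THF, rt → 35 °C
Reagents that add atoms: none
Why: Acid-catalysed transacetalisation of the three aryl methoxymethyl ethers to methanol; dilute acid and low temperature are chosen to spare the tertiary carbinol and the ring D alkene, and no base is present, so C2 cannot be lost by retro-oxa-Michael opening.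

## Compound list

1 | phloroglucinol (benzene-1,3,5-triol) | Oc1cc(O)cc(O)c1 | starting material
2 | acrylic acid (prop-2-enoic acid) | C=CC(=O)O | starting material
3 | 3-(2,4,6-trihydroxyphenyl)propanoic acid | OC(=O)CCc1c(O)cc(O)cc1O | intermediate (not isolated)
4 | 5,7-dihydroxychroman-2-one | O=C1CCc2c(O)cc(O)cc2O1 | intermediate
5 | 5,7-bis(methoxymethoxy)chroman-2-one | O=C1CCc2c(OCOC)cc(OCOC)cc2O1 | intermediate
6 | 4-[2-hydroxy-4,6-bis(methoxymethoxy)phenyl]butan-2-one (present as its magnesium phenoxide) | CC(=O)CCc1c(O)cc(OCOC)cc1OCOC | intermediate (not isolated)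
7 | 2-(3-hydroxy-3-methylbutyl)-3,5-bis(methoxymethoxy)phenol | CC(C)(O)CCc1c(O)cc(OCOC)cc1OCOC | intermediate
8 | 2-(hydroxymethyl)-6-(3-hydroxy-3-methylbutyl)-3,5-bis(methoxymethoxy)phenol | CC(C)(O)CCc1c(O)c(CO)c(OCOC)cc1OCOC | intermediate (not isolated)
9 | 2-hydroxy-3-(3-hydroxy-3-methylbutyl)-4,6-bis(methoxymethoxy)benzaldehyde | CC(C)(O)CCc1c(O)c(C=O)c(OCOC)cc1OCOC | intermediate
10 | 2-(1-hydroxyethyl)-6-(3-hydroxy-3-methylbutyl)-3,5-bis(methoxymethoxy)phenol (racemic at the carbinol carbon) | CC(O)c1c(O)c(CCC(C)(C)O)c(OCOC)cc1OCOC | intermediate
11 | 1-[2-hydroxy-3-(3-hydroxy-3-methylbutyl)-4,6-bis(methoxymethoxy)phenyl]ethan-1-one | CC(=O)c1c(O)c(CCC(C)(C)O)c(OCOC)cc1OCOC | intermediate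
12 | 2,4-dihydroxybenzaldehyde | O=Cc1ccc(O)cc1O | starting material
13 | 3-chloro-3-methylbut-1-yne | CC(C)(Cl)C#C | starting material
14 | 2-hydroxy-4-[(2-methylbut-3-yn-2-yl)oxy]benzaldehyde | C#CC(C)(C)Oc1ccc(C=O)c(O)c1 | intermediate
15 | 2-(methoxymethoxy)-4-[(2-methylbut-3-yn-2-yl)oxy]benzaldehyde | C#CC(C)(C)Oc1ccc(C=O)c(OCOC)c1 | intermediate
16 | 4-hydroxy-2-(methoxymethoxy)-5-(3-methylbuta-1,2-dien-1-yl)benzaldehyde | CC(C)=C=Cc1cc(C=O)c(OCOC)cc1O | intermediate (not isolated)
17 | 6-(methoxymethoxy)-3-(3-methylbut-2-en-1-ylidene)-4-oxocyclohexa-1,5-diene-1-carbaldehyde | O=CC1=CC(=CC=C(C)C)C(=O)C=C1OCOC | intermediate (not isolated)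
18 | 7-(methoxymethoxy)-2,2-dimethyl-2H-chromene-6-carbaldehyde | COCOc1cc2OC(C)(C)C=Cc2cc1C=O | intermediate
19 | 3-hydroxy-1-[2-hydroxy-3-(3-hydroxy-3-methylbutyl)-4,6-bis(methoxymethoxy)phenyl]-3-[7-(methoxymethoxy)-2,2-dimethyl-2H-chromen-6-yl]propan-1-one | CC(C)(O)CCc1c(O)c(C(=O)CC(O)c2cc3C=CC(C)(C)Oc3cc2OCOC)c(OCOC)cc1OCOC | intermediate (not isolated)
20 | (E)-1-[2-hydroxy-3-(3-hydroxy-3-methylbutyl)-4,6-bis(methoxymethoxy)phenyl]-3-[7-(methoxymethoxy)-2,2-dimethyl-2H-chromen-6-yl]prop-2-en-1-one | CC(C)(O)CCc1c(O)c(C(=O)/C=C/c2cc3C=CC(C)(C)Oc3cc2OCOC)c(OCOC)cc1OCOC | intermediate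
21 | (2S)-8-(3-hydroxy-3-methylbutyl)-5,7-bis(methoxymethoxy)-2-[7-(methoxymethoxy)-2,2-dimethyl-2H-chromen-6-yl]chroman-4-one | CC(C)(O)CCc1c(OCOC)cc(OCOC)c2c1O[C@H](c1cc3c(cc1OCOC)OC(C)(C)C=C3)CC2=O | intermediate
22 | (2S)-5,7-dihydroxy-2-(7-hydroxy-2,2-dimethyl-2H-chromen-6-yl)-8-(3-hydroxy-3-methylbutyl)chroman-4-one | CC(C)(O)CCc1c(O)cc(O)c2c1O[C@H](c1cc3c(cc1O)OC(C)(C)C=C3)CC2=O | target

## Step count and least certain steps

Total: 12 steps. Longest linear sequence: 9 steps (steps 1 to 6 and 10 to 12, from 1). The ring B branch is 3 steps (7 to 9).

**Step 3 (key).** The sequence may stall after the first addition if the ketone magnesium phenoxide is enolised instead of attacked. An acidic work-up would also cyclise the product to a dimethylchroman. The fallback sets out from 5 and returns at 7. Ring-opening aminolysis of 5 with MeNH(OMe)·HCl and iPrMgCl in THF gives 3-[2-hydroxy-4,6-bis(methoxymethoxy)phenyl]-N-methoxy-N-methylpropanamide F1. MeMgBr then stops cleanly at ketone 6, which is isolated. A non-basic organocerium reagent (MeLi, CeCl3, THF, −78 °C) adds the second methyl group to give 7.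

**Step 11.** Facial discrimination may be poor for an unactivated, very electron-rich enone, and enantiomeric purity may erode by reversible ring opening under the basic catalyst. The fallback sets out from 20 and returns at 21. Unselective closure with NaOAc in EtOH at reflux gives racemic 8-(3-hydroxy-3-methylbutyl)-5,7-bis(methoxymethoxy)-2-[7-(methoxymethoxy)-2,2-dimethyl-2H-chromen-6-yl]chroman-4-one F2. Preparative supercritical-fluid chromatography on an amylose tris(3,5-dimethylphenylcarbamate) phase then delivers 21. The unwanted (2R)-8-(3-hydroxy-3-methylbutyl)-5,7-bis(methoxymethoxy)-2-[7-(methoxymethoxy)-2,2-dimethyl-2H-chromen-6-yl]chroman-4-one F3 is re-equilibrated to F2 with the same base and recycled.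

**Step 9.** The [3,3] shift may go in part to C3, because both ortho carbons are activated, which would give the angular chromene. The fallback sets out from 12 and returns at 18, and fixes the site with a halogen.
- Br2 in AcOH gives 5-bromo-2,4-dihydroxybenzaldehyde F4.
- Heck coupling with 2-methylbut-3-en-2-ol (Pd(OAc)2, P(o-tol)3, Et3N, DMF, 100 °C) gives 2,4-dihydroxy-5-[(E)-3-hydroxy-3-methylbut-1-en-1-yl]benzaldehyde F5.
- Mild acid (pyridinium tosylate, toluene, 80 °C) closes the allylic cation onto the 4-OH to give 7-hydroxy-2,2-dimethyl-2H-chromene-6-carbaldehyde F6.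
- MOMCl and iPr2NEt convert F6 into 18.

**Step 12.** Acid may ionise the tertiary carbinol, with ring closure onto O7, may add to the ring D alkene, or may ionise O1–C2 with partial racemisation. The fallback sets out from 21 and returns at 22, and replaces protic hydrolysis by silyl transfer. TMSOTf and 2,2'-bipyridyl in MeCN at 0 °C exchange the aryl acetals for silyl ethers and silylate the carbinol. This gives (2S)-2-[2,2-dimethyl-7-(trimethylsilyloxy)-2H-chromen-6-yl]-8-[3-methyl-3-(trimethylsilyloxy)butyl]-5,7-bis(trimethylsilyloxy)chroman-4-one F7. Water and a trace of citric acid in THF at 0 °C hydrolyse F7 to 22.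

**Step 6 (with step 5).** The ortho-hydroxybenzylic alcohol may lose water to an ortho-quinone methide that oligomerises, and the electron-rich phenol may couple oxidatively on the oxidant surface. The fallback sets out from 9 and returns at 11, and caps the phenol before the alcohol is made.
- TESOTf and 2,6-lutidine give 4,6-bis(methoxymethoxy)-3-[3-methyl-3-(triethylsilyloxy)butyl]-2-(triethylsilyloxy)benzaldehyde F8.
- MeMgBr at −78 °C gives 1-{4,6-bis(methoxymethoxy)-3-[3-methyl-3-(triethylsilyloxy)butyl]-2-(triethylsilyloxy)phenyl}ethan-1-ol F9.
- Dess–Martin periodinane with NaHCO3 gives 1-{4,6-bis(methoxymethoxy)-3-[3-methyl-3-(triethylsilyloxy)butyl]-2-(triethylsilyloxy)phenyl}ethan-1-one F10.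
- Bu4NF buffered with AcOH removes both silyl groups to give 11.

**Step 1.** A second annulation of the trihydric phenol, C-acylation in place of conjugate C-alkylation, or polymerisation of acrylic acid may compete. The fallback sets out from 1 and returns at 4. Ethyl propiolate with ZnCl2 at 100 °C gives 5,7-dihydroxy-2H-chromen-2-one F11. Hydrogenation of its C3=C4 bond (H2, Pd/C, EtOH) gives 4.

## Further compounds

F1 | step 3 | 3-[2-hydroxy-4,6-bis(methoxymethoxy)phenyl]-N-methoxy-N-methylpropanamide | CON(C)C(=O)CCc1c(O)cc(OCOC)cc1OCOC
F2 | step 11 | racemic 8-(3-hydroxy-3-methylbutyl)-5,7-bis(methoxymethoxy)-2-[7-(methoxymethoxy)-2,2-dimethyl-2H-chromen-6-yl]chroman-4-one | CC(C)(O)CCc1c(OCOC)cc(OCOC)c2c1OC(c1cc3c(cc1OCOC)OC(C)(C)C=C3)CC2=O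
F3 | step 11 | (2R)-8-(3-hydroxy-3-methylbutyl)-5,7-bis(methoxymethoxy)-2-[7-(methoxymethoxy)-2,2-dimethyl-2H-chromen-6-yl]chroman-4-one | CC(C)(O)CCc1c(OCOC)cc(OCOC)c2c1O[C@@H](c1cc3c(cc1OCOC)OC(C)(C)C=C3)CC2=O
F4 | step 9 | 5-bromo-2,4-dihydroxybenzaldehyde | O=Cc1cc(Br)c(O)cc1O
F5 | step 9 | 2,4-dihydroxy-5-[(E)-3-hydroxy-3-methylbut-1-en-1-yl]benzaldehyde | CC(C)(O)/C=C/c1cc(C=O)c(O)cc1O
F6 | step 9 | 7-hydroxy-2,2-dimethyl-2H-chromene-6-carbaldehyde | CC1(C)C=Cc2cc(C=O)c(O)cc2O1
F7 | step 12 | (2S)-2-[2,2-dimethyl-7-(trimethylsilyloxy)-2H-chromen-6-yl]-8-[3-methyl-3-(trimethylsilyloxy)butyl]-5,7-bis(trimethylsilyloxy)chroman-4-one | C[Si](C)(C)OC(C)(C)CCc1c(O[Si](C)(C)C)cc(O[Si](C)(C)C)c2c1O[C@H](c1cc3c(cc1O[Si](C)(C)C)OC(C)(C)C=C3)CC2=O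
F8 | step 6 | 4,6-bis(methoxymethoxy)-3-[3-methyl-3-(triethylsilyloxy)butyl]-2-(triethylsilyloxy)benzaldehyde | CC[Si](CC)(CC)OC(C)(C)CCc1c(O[Si](CC)(CC)CC)c(C=O)c(OCOC)cc1OCOC
F9 | step 6 | 1-{4,6-bis(methoxymethoxy)-3-[3-methyl-3-(triethylsilyloxy)butyl]-2-(triethylsilyloxy)phenyl}ethan-1-ol | CC[Si](CC)(CC)OC(C)(C)CCc1c(O[Si](CC)(CC)CC)c(C(C)O)c(OCOC)cc1OCOC
F10 | step 6 | 1-{4,6-bis(methoxymethoxy)-3-[3-methyl-3-(triethylsilyloxy)butyl]-2-(triethylsilyloxy)phenyl}ethan-1-one | CC[Si](CC)(CC)OC(C)(C)CCc1c(O[Si](CC)(CC)CC)c(C(C)=O)c(OCOC)cc1OCOC
F11 | step 1 | 5,7-dihydroxy-2H-chromen-2-one | O=c1ccc2c(O)cc(O)cc2o1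
A1 | alternative 1 | (2S)-5,7-bis(methoxymethoxy)-2-[7-(methoxymethoxy)-2,2-dimethyl-2H-chromen-6-yl]-8-[3-methyl-3-(triethylsilyloxy)butyl]chroman-4-one | CC[Si](CC)(CC)OC(C)(C)CCc1c(OCOC)cc(OCOC)c2c1O[C@H](c1cc3c(cc1OCOC)OC(C)(C)C=C3)CC2=O
A2 | alternative 1 | 2-({1-[7-(methoxymethoxy)-2,2-dimethyl-2H-chromen-6-yl]ethenyl}oxy)-4,6-bis(methoxymethoxy)-3-[3-methyl-3-(triethylsilyloxy)butyl]benzaldehyde | CC[Si](CC)(CC)OC(C)(C)CCc1c(OCOC)cc(OCOC)c(C=O)c1OC(=C)c1cc2C=CC(C)(C)Oc2cc1OCOC
A3 | alternative 2 | (E)-1-{2-hydroxy-4,6-bis(methoxymethoxy)-3-[3-(methoxymethoxy)-3-methylbutyl]phenyl}-3-[7-(methoxymethoxy)-2,2-dimethyl-2H-chromen-6-yl]prop-2-en-1-one | COCOC(C)(C)CCc1c(O)c(C(=O)/C=C/c2cc3C=CC(C)(C)Oc3cc2OCOC)c(OCOC)cc1OCOC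
A4 | alternative 2 | 3,5-bis(methoxymethoxy)-2-[3-(methoxymethoxy)-3-methylbutyl]-6-(trimethylsilyl)phenyl trifluoromethanesulfonate | COCOC(C)(C)CCc1c(OS(=O)(=O)C(F)(F)F)c([Si](C)(C)C)c(OCOC)cc1OCOC
A5 | alternative 2 | (E)-3-[7-(methoxymethoxy)-2,2-dimethyl-2H-chromen-6-yl]prop-2-enoic acid | OC(=O)/C=C/c1cc2C=CC(C)(C)Oc2cc1OCOC
A6 | alternative 2 | 1,2-didehydro-4,6-bis(methoxymethoxy)-3-[3-(methoxymethoxy)-3-methylbutyl]benzene | COCOC(C)(C)CCC1=C(OCOC)C=C(OCOC)C#C1
A7 | alternative 3 | 4-[(2S,4S)-2-(7-hydroxy-2,2-dimethyl-2H-chromen-6-yl)-4-methoxy-5,7-bis(methoxymethoxy)chroman-8-yl]-2-methylbutan-2-ol | CC(C)(O)CCc1c(OCOC)cc(OCOC)c2c1O[C@H](c1cc3c(cc1O)OC(C)(C)C=C3)C[C@@H]2OC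
A8 | alternative 3 | 6-ethenyl-2,2-dimethyl-2H-chromen-7-ol | C=Cc1cc2C=CC(C)(C)Oc2cc1O
A9 | alternative 3 | 2-(3-hydroxy-3-methylbutyl)-6-(methoxymethylidene)-3,5-bis(methoxymethoxy)cyclohexa-2,4-dien-1-one | COC=C1C(=O)C(CCC(C)(C)O)=C(OCOC)C=C1OCOC
A10 | alternative 3 | trimethyl orthoformate | COC(OC)OC
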